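**Retrosynthetic overview**
1. Target quinone ⇐ its hydroquinone (Ag2O) ⇐ ring C6–C1′ bond, made by BF3-promoted allylation of the C1 carbonyl of 2-methoxy-5-methyl-1,4-benzoquinone with all-E decaprenyl tributylstannane, followed by [3,3] shift of the allyl group to C6.
2. Decaprenyl stannane ⇐ decaprenol ⇐ C45 + C5 (C4′–C5′ bond): lithiated solanesyl p-tolyl sulfone + an (E)-C5 allylic bromide, then Pd-catalysed reductive desulfonylation.
3. C5 bromide ⇐ prenol (silylation, E-selective SeO2 oxidation, Appel bromination); sulfone ⇐ natural all-E solanesol.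
4. Rings: the single six-membered ring is never constructed; it comes from 2-methoxy-5-methylphenol, oxidised to the quinone before the coupling.

Assumption: the target has no stereocentre, so "single enantiomer" is read as the single all-E isomer (nine E trisubstituted alkenes). Chain carbons are numbered C1′ (ring-bound CH2) outward; ring carbons are numbered as in 2-methoxy-5-methyl-1,4-benzoquinone (C1 = carbonyl next to the methoxy carbon). TBDPS = tert-butyldiphenylsilyl.

**Route**

Step 1
Reactants: 1 2-methoxy-5-methylphenol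
Product: 2 2-methoxy-5-methyl-1,4-benzoquinone
Conditions: K2[ON(SO3)2] (2.2 equiv), KH2PO4, H2O/acetone, 0 °C → rt
Reagents that add atoms: potassium nitrosodisulfonate, [K+].[K+].[O]N(S(=O)(=O)[O-])S(=O)(=O)[O-]
Why: Teuber oxidation, in which the nitroxyl radical removes the phenolic hydrogen and a second equivalent delivers oxygen to the free para carbon, giving the p-quinone with methyl and methoxy untouched (no stereocentre).

Step 2
Reactants: 3 solanesol, (all-E)-nonaprenol
Product: 4 (all-E)-solanesyl bromide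
Conditions: PBr3 (0.4 equiv), pyridine (cat.), Et2O/hexane, −10 → 0 °C
Reagents that add atoms: phosphorus tribromide, BrP(Br)Br
Why: SN2 displacement of the phosphite ester of a primary allylic alcohol by bromide at low temperature keeps the 2E alkene and the rest of the chain intact.

Step 3
Reactants: 4 (all-E)-solanesyl bromide
Product: 5 (all-E)-solanesyl p-tolyl sulfone
Conditions: p-TolSO2Na (1.5 equiv), DMF, rt
Reagents that add atoms: sodium p-toluenesulfinate, [Na+].[O-]S(=O)c1ccc(C)cc1
Why: S-alkylation of the sulfinate by the primary allylic bromide (SN2) gives a crystallisable sulfone with the alkene geometry unchanged.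

Step 4
Reactants: 6 prenol (3-methylbut-2-en-1-ol)
Product: 7 prenyl TBDPS ether, tert-butyl[(3-methylbut-2-en-1-yl)oxy]diphenylsilane
Conditions: TBDPSCl (1.05 equiv), imidazole (2 equiv), DMF, rt
Reagents that add atoms: tert-butylchlorodiphenylsilane, CC(C)(C)[Si](Cl)(c1ccccc1)c1ccccc1
Why: Standard imidazole-mediated O-silylation of a primary alcohol gives an ether that survives the oxidation, the organolithium and the hydride steps that follow.

Step 5
Reactants: 7 prenyl TBDPS ether
Product: 8 (E)-4-[(tert-butyldiphenylsilyl)oxy]-2-methylbut-2-en-1-ol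
Conditions: SeO2 (0.5 equiv), t-BuOOH (2 equiv), salicylic acid (0.1 equiv), CH2Cl2, 0 °C → rt, stopped at about 70% conversion
Reagents that add atoms: tert-butyl hydroperoxide, CC(C)(C)OO (oxygen relayed by the SeO2 catalyst)
Why: Riley–Sharpless allylic oxidation (ene reaction, then [2,3] shift) hydroxylates only the methyl group trans to the chain, which sets the E alkene of the future first isoprene unit.

Step 6
Reactants: 8 (E)-4-[(tert-butyldiphenylsilyl)oxy]-2-methylbut-2-en-1-ol
Product: 9 (E)-[(4-bromo-3-methylbut-2-en-1-yl)oxy](tert-butyl)diphenylsilane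
Conditions: CBr4 (1.2 equiv), PPh3 (1.25 equiv), CH2Cl2, 0 °C
Reagents that add atoms: carbon tetrabromide, BrC(Br)(Br)Br
Why: Appel bromination converts the primary allylic alcohol by SN2 under neutral conditions, so the E geometry and the silyl ether are kept.

Step 7
Reactants: 5 (all-E)-solanesyl p-tolyl sulfone; 9 (E)-C5 allylic bromide
Product: 11 (all-E)-decaprenyl TBDPS ether bearing a p-tolylsulfonyl group at C5′ (racemic at C5′), via α-lithio solanesyl p-tolyl sulfone 10 (not isolated)
Conditions: n-BuLi (1.05 equiv), THF, −78 °C; then 9, −78 → −20 °C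
Reagents that add atoms: none
Why: Alkylation of the α-sulfonyl allyl carbanion at its α-carbon by the primary allylic bromide (Julia-type sulfone coupling, SN2) forms the C4′–C5′ bond without touching any alkene; the new C5′ stereocentre is racemic and is erased in step 8.

Step 8
Reactants: 11 C5′-sulfonyl decaprenyl TBDPS ether
Product: 12 (all-E)-decaprenyl TBDPS ether
Conditions: PdCl2(dppp) (5 mol%, dppp = 1,3-bis(diphenylphosphino)propane), LiBHEt3 (2.5 equiv), THF, 0 °C
Reagents that add atoms: none
Why: Zerovalent palladium, formed from the divalent precatalyst by the hydride, ionises the allylic sulfone to a π-allyl complex and hydride attacks the less substituted terminus C5′ (Tsuji–Trost-type reductive desulfonylation), so the 6′E alkene stays in place with its geometry.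

Step 9
Reactants: 12 (all-E)-decaprenyl TBDPS ether
Product: 13 (all-E)-decaprenol
Conditions: Bu4NF (1.2 equiv), THF, 0 °C → rt
Reagents that add atoms: none
Why: Fluoride-driven Si–O cleavage frees the primary allylic alcohol under conditions inert to the polyene.

Step 10
Reactants: 13 (all-E)-decaprenol
Product: 14 (all-E)-decaprenyl bromide
Conditions: PBr3 (0.4 equiv), pyridine (cat.), Et2O/hexane, −10 → 0 °C; used crude
Reagents that add atoms: phosphorus tribromide, BrP(Br)Br
Why: Same SN2 bromination of a primary allylic alcohol as in step 2, which retains the 2′E alkene.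

Step 11
Reactants: 14 (all-E)-decaprenyl bromide
Product: 15 (all-E)-decaprenyl tributylstannane
Conditions: Bu3SnH, LiN(i-Pr)2, THF, 0 °C (gives Bu3SnLi); then 14, −78 °C; chromatography on Et3N-deactivated silica
Reagents that add atoms: tributyltin hydride, CCCC[SnH](CCCC)CCCC (delivered as tributylstannyllithium, [Li][Sn](CCCC)(CCCC)CCCC)
Why: The stannyl anion displaces the primary allylic bromide by SN2 at −78 °C, giving the linear allylstannane with the 2′E alkene retained.

Step 12
Reactants: 15 (all-E)-decaprenyl tributylstannane; 2 2-methoxy-5-methyl-1,4-benzoquinone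
Product: 17 2-[(all-E)-decaprenyl]-6-methoxy-3-methylbenzene-1,4-diol, via C1 quinol 16 (not isolated)
Conditions: BF3·OEt2 (2 equiv), CH2Cl2, −78 → −40 °C (15 added to 2, 1.3 equiv); then H2O; used crude
Reagents that add atoms: none
Why: Lewis-acid-promoted carbonyl allylation by the allylstannane (Naruta quinone allylation) occurs through the γ-carbon at C1, the ketone-like carbonyl (C4 is a deactivated vinylogous ester), to give quinol 16; its tertiary allyl group then moves by a BF3-accelerated [3,3] shift to C6, the only CH carbon next to C1, and tautomerises to the hydroquinone, a chair transition state with the long chain pseudo-equatorial returning the linear 2′E chain with no stereocentre left.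

Step 13
Reactants: 17 decaprenyl hydroquinone
Product: 18 2-[(all-E)-decaprenyl]-6-methoxy-3-methyl-1,4-benzoquinone (target, CID25010748)
Conditions: Ag2O (2 equiv), Na2SO4, Et2O, rt, dark; silica chromatography, then crystallisation from EtOH/acetone to remove any 2′Z isomer
Reagents that add atoms: none
Why: Mild two-electron oxidation of the hydroquinone to the quinone by Ag2O does not affect the nine isolated alkenes.

**Compound list**
1 | 2-methoxy-5-methylphenol | COc1ccc(C)cc1O | starting material
2 | 2-methoxy-5-methyl-1,4-benzoquinone | COC1=CC(=O)C(C)=CC1=O | intermediate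
3 | solanesol, (all-E)-nonaprenol | OC/C=C(\C)CC/C=C(\C)CC/C=C(\C)CC/C=C(\C)CC/C=C(\C)CC/C=C(\C)CC/C=C(\C)CC/C=C(\C)CCC=C(C)C | starting material
4 | (all-E)-solanesyl bromide | BrC/C=C(\C)CC/C=C(\C)CC/C=C(\C)CC/C=C(\C)CC/C=C(\C)CC/C=C(\C)CC/C=C(\C)CC/C=C(\C)CCC=C(C)C | intermediate
5 | (all-E)-solanesyl p-tolyl sulfone | Cc1ccc(cc1)S(=O)(=O)C/C=C(\C)CC/C=C(\C)CC/C=C(\C)CC/C=C(\C)CC/C=C(\C)CC/C=C(\C)CC/C=C(\C)CC/C=C(\C)CCC=C(C)C | intermediate
6 | prenol, 3-methylbut-2-en-1-ol | CC(C)=CCO | starting material
7 | prenyl TBDPS ether | CC(C)=CCO[Si](c1ccccc1)(c1ccccc1)C(C)(C)C | intermediate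
8 | (E)-4-[(tert-butyldiphenylsilyl)oxy]-2-methylbut-2-en-1-ol | OC/C(C)=C/CO[Si](c1ccccc1)(c1ccccc1)C(C)(C)C | intermediate
9 | (E)-[(4-bromo-3-methylbut-2-en-1-yl)oxy](tert-butyl)diphenylsilane | BrC/C(C)=C/CO[Si](c1ccccc1)(c1ccccc1)C(C)(C)C | intermediate
10 | α-lithio solanesyl p-tolyl sulfone (not isolated) | Cc1ccc(cc1)S(=O)(=O)C([Li])/C=C(\C)CC/C=C(\C)CC/C=C(\C)CC/C=C(\C)CC/C=C(\C)CC/C=C(\C)CC/C=C(\C)CC/C=C(\C)CCC=C(C)C | intermediate
11 | (all-E)-decaprenyl TBDPS ether with p-tolylsulfonyl at C5′, racemic at C5′ | CC(C)(C)[Si](c1ccccc1)(c1ccccc1)OC/C=C(\C)CC(S(=O)(=O)c1ccc(C)cc1)/C=C(\C)CC/C=C(\C)CC/C=C(\C)CC/C=C(\C)CC/C=C(\C)CC/C=C(\C)CC/C=C(\C)CC/C=C(\C)CCC=C(C)C | intermediate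
12 | (all-E)-decaprenyl TBDPS ether | CC(C)(C)[Si](c1ccccc1)(c1ccccc1)OC/C=C(\C)CC/C=C(\C)CC/C=C(\C)CC/C=C(\C)CC/C=C(\C)CC/C=C(\C)CC/C=C(\C)CC/C=C(\C)CC/C=C(\C)CCC=C(C)C | intermediate
13 | (all-E)-decaprenol | OC/C=C(\C)CC/C=C(\C)CC/C=C(\C)CC/C=C(\C)CC/C=C(\C)CC/C=C(\C)CC/C=C(\C)CC/C=C(\C)CC/C=C(\C)CCC=C(C)C | intermediate
14 | (all-E)-decaprenyl bromide | BrC/C=C(\C)CC/C=C(\C)CC/C=C(\C)CC/C=C(\C)CC/C=C(\C)CC/C=C(\C)CC/C=C(\C)CC/C=C(\C)CC/C=C(\C)CCC=C(C)C | intermediate
15 | (all-E)-decaprenyl tributylstannane | CCCC[Sn](CCCC)(CCCC)C/C=C(\C)CC/C=C(\C)CC/C=C(\C)CC/C=C(\C)CC/C=C(\C)CC/C=C(\C)CC/C=C(\C)CC/C=C(\C)CC/C=C(\C)CCC=C(C)C | intermediate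
16 | C1 quinol: 4-hydroxy-5-methoxy-2-methylcyclohexa-2,5-dien-1-one carrying at C4 the allyl-transposed (tertiary) decaprenyl group C(CH3)(CH=CH2)CH2CH2-[all-E C40 chain], diastereomer mixture (not isolated) | COC1=CC(=O)C(C)=CC1(O)C(C)(C=C)CC/C=C(\C)CC/C=C(\C)CC/C=C(\C)CC/C=C(\C)CC/C=C(\C)CC/C=C(\C)CC/C=C(\C)CC/C=C(\C)CCC=C(C)C | intermediate
17 | 2-[(all-E)-decaprenyl]-6-methoxy-3-methylbenzene-1,4-diol | COc1cc(O)c(C)c(C/C=C(\C)CC/C=C(\C)CC/C=C(\C)CC/C=C(\C)CC/C=C(\C)CC/C=C(\C)CC/C=C(\C)CC/C=C(\C)CC/C=C(\C)CCC=C(C)C)c1O | intermediate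
18 | 2-[(all-E)-decaprenyl]-6-methoxy-3-methyl-1,4-benzoquinone | COC1=CC(=O)C(C)=C(C/C=C(\C)CC/C=C(\C)CC/C=C(\C)CC/C=C(\C)CC/C=C(\C)CC/C=C(\C)CC/C=C(\C)CC/C=C(\C)CC/C=C(\C)CCC=C(C)C)C1=O | target

**Totals**
Total step count: 13. Longest linear sequence: 10 steps (prenol 6 → 18, steps 4–13); the solanesol branch is 9 steps and the quinone branch is 1 step before the coupling.

**Three steps most likely to fail**

Step 12 (quinone allylation). The risks are attack at the C4 carbonyl, which would place the chain at C3; partial loss of 2′E geometry in the allyl shift; and acid-induced protodestannylation or polyene cyclisation. The fallback sets out from 2 and 13 and comes back at 17. Quinone 2 is reduced with aqueous Na2S2O4 in Et2O to 2-methoxy-5-methylbenzene-1,4-diol F1. F1 is then alkylated with decaprenol 13 under BF3·OEt2 in dioxane/Et2O at room temperature; this is a Friedel–Crafts allylation in which the allyl cation enters para to the methoxy group, the same ring carbon as in the main route. The product is 17, which is oxidised as in step 13, and stannane 15 is not needed.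

Step 8 (reductive desulfonylation). The risks are hydride delivery to the wrong π-allyl terminus, giving a double-bond-shifted isomer, E/Z erosion at C6′, or a stalled reaction on the large lipophilic substrate. The fallback sets out from 4 and comes back at 13, bypassing 5 and 9–12. Bromide 4 is alkylated with LiCH2C≡CSiMe3 (from 1-(trimethylsilyl)propyne and n-BuLi, THF, −78 °C) to give 1-(trimethylsilyl)-3-solanesylprop-1-yne F2. K2CO3 in MeOH/THF removes the silyl group to give 3-solanesylprop-1-yne F3. Negishi carboalumination (AlMe3, Cp2ZrCl2 catalyst, CH2Cl2) adds methyl and aluminium syn across the alkyne to give the (E)-alkenyldimethylalane F4. Treatment of F4 with n-BuLi and then paraformaldehyde gives 13, with the 2′E alkene fixed by the syn addition.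

Step 11 (stannylation). The risks are Wurtz-type dimerisation through halogen–metal exchange, some SN2′ attack giving the tertiary stannane, and protodestannylation of 15 during purification. The fallback sets out from 14 (with 2) and comes back at 16. Bromide 14 is stirred with In powder in DMF at room temperature to form the allylindium reagent, written in its simplest form as decaprenylindium dibromide F5. F5 is added to quinone 2 at −40 °C; this Barbier-type carbonyl allylation attacks the C1 carbonyl through the γ-carbon and gives quinol 16. Brief treatment of 16 with BF3·OEt2 at −40 °C then brings about the shift to 17.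

**Further compounds**
F1 | step 12 | 2-methoxy-5-methylbenzene-1,4-diol | COc1cc(O)c(C)cc1O
F2 | step 8 | 1-(trimethylsilyl)-3-solanesylprop-1-yne | C[Si](C)(C)C#CCC/C=C(\C)CC/C=C(\C)CC/C=C(\C)CC/C=C(\C)CC/C=C(\C)CC/C=C(\C)CC/C=C(\C)CC/C=C(\C)CCC=C(C)C
F3 | step 8 | 3-solanesylprop-1-yne | C#CCC/C=C(\C)CC/C=C(\C)CC/C=C(\C)CC/C=C(\C)CC/C=C(\C)CC/C=C(\C)CC/C=C(\C)CC/C=C(\C)CCC=C(C)C
F4 | step 8 | (E)-dimethyl(2-methyl-4-solanesylbut-1-en-1-yl)alane | C[Al](C)/C=C(\C)CC/C=C(\C)CC/C=C(\C)CC/C=C(\C)CC/C=C(\C)CC/C=C(\C)CC/C=C(\C)CC/C=C(\C)CC/C=C(\C)CCC=C(C)C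
F5 | step 11 | (all-E)-decaprenylindium dibromide | Br[In](Br)C/C=C(\C)CC/C=C(\C)CC/C=C(\C)CC/C=C(\C)CC/C=C(\C)CC/C=C(\C)CC/C=C(\C)CC/C=C(\C)CC/C=C(\C)CCC=C(C)C
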